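**Retrosynthetic overview**
1. Last bond, formed at the anode: C8–O1″. Oxidation of the 5-hydroxy ring A of dihydrofuran carbinol 9 lets the ortho-OH of ring A″ attack C8 (para to 5-OH, ipso to C3″), closing the spiro-chromanone ring and leaving the dienone.
2. Dihydrofuran ring ⇐ O7–C2″: p-quinone methide from the open-chain triol carbinol 7, closed 5-exo by the flavan 7-OH.
3. 7 ⇐ C8–C3″: hydroxyalkylation of (−)-epiafzelechin by the central C=O of a vicinal triketone, then NaBH4 reduction of the 4-hydroxybenzoyl C=O.
4. Triketone (stored as its benzofuranone hemiketal 4) ⇐ kaempferol by anodic two-electron oxidation with ring contraction.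
5. Ring order: flavan rings bought → dihydrofuran ring → spiro-chromanone ring. Stereocentres: C2 and C3 bought; C3″ made in the coupling; C2″ and C8 set by C3″.

Assumption: kaempferol and (−)-epiafzelechin (2R,3R) are bought as catalogue flavonoids; double-primed locants (2″, 3″, 4″, O1″, rings A″ and B″) are those of the kaempferol-derived C6–C3–C6 unit, unprimed ones those of the flavan.

**Step 1**
Reactants: 1 kaempferol
Product: 4 benzofuranone hemiketal 2,4,6-trihydroxy-2-(4-hydroxybenzoyl)benzofuran-3(2H)-one (racemic), via 2-hydroxychromane-3,4-dione 2 (not isolated), via open triketone 3 (not isolated)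
Conditions: graphite-felt anode, Pt cathode, divided cell, +0.85 V vs Ag/AgCl, 2.1 F/mol, LiClO4 (0.1 M), MeCN–H2O 1:1, 20 °C
Reagents that add atoms: water, O
Why: Known anodic two-electron oxidation of a flavonol: the enol/4′-phenol system is oxidised to a quinone-methide cation, water adds at C2 to give 2, and ring–chain tautomerism through triketone 3 recloses the ring A oxygen onto the central carbonyl (oxidative ring contraction) to give 4; no lasting stereocentre is made because 4 is a racemic, ring-opening hemiketal.

**Step 2**
Reactants: 4 benzofuranone hemiketal (1.5 equiv); 5 (−)-epiafzelechin (2R,3R)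
Product: 7 triol carbinol (2S)-2,3-dihydroxy-3-(4-hydroxyphenyl)-2-[(2R,3R)-3,5,7-trihydroxy-2-(4-hydroxyphenyl)chroman-8-yl]-1-(2,4,6-trihydroxyphenyl)propan-1-one (= 3″S; both C2″ epimers), via keto carbinol 6 (not isolated)
Conditions: EtOH–H2O 1:1, N2, 35 °C, 24 h; then NaBH4 (2 equiv), 0 °C, 30 min
Reagents that add atoms: none
Why: In solution hemiketal 4 stays in ring–chain equilibrium with its open vicinal tricarbonyl form (the triketone met in step 1), whose central carbonyl undergoes Friedel–Crafts-type hydroxyalkylation by the phloroglucinol ring at C8 (major over C6, as in the 8-C-ascorbyl catechins) to give 6; NaBH4 then reduces the 4-hydroxybenzoyl ketone chemoselectively, because the 2,4,6-trihydroxyaryl ketone is shielded by two hydrogen bonds and three donor oxygens. C3″ forms remote from the bought flavan centres, so about 1:1 of both epimers is expected and the 3″S compound shown is carried on beside its epimer until the rigid spirocycles are separated after step 3. The C2″ mixture does not matter because that centre is ionised in step 3.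

**Step 3**
Reactants: 7 triol carbinol
Product: 10 CNP0170480.3 (2R,3R,8S,2″S,3″R), via quinone methide 8 (not isolated), via dihydrofuran carbinol 9 (not isolated)
Conditions: p-TsOH·H2O (5 mol %), HFIP, 25 °C, 3 h; then MeCN (to HFIP–MeCN 9:1), n-Bu4NBF4 (0.05 M), graphite anode, Pt cathode, undivided cell, 2 mA/cm2, 2.2 F/mol, 0 °C
Reagents that add atoms: none
Why: Proposed new method: acid in HFIP first ionises the p-hydroxybenzylic alcohol of 7 to p-quinone methide 8, which the flavan 7-OH closes 5-exo-trig to dihydrobenzofuran 9 (known HFIP-promoted p-quinone-methide oxa-Michael chemistry); the closure is reversible, so the aryl group settles trans to the bulky aroyl group, that is cis to 3″-OH (2″S). The new part is the anodic step: flavan ring A of 9 (a 5-phenol flanked by two ether oxygens) is the only ring oxidised at low potential, since ring A″ is an acyl-deactivated, hydrogen-bonded phloroglucinol and the two 4-hydroxyphenyl rings oxidise later. The resulting phenoxonium ion is captured at C8, para to 5-OH and ipso to C3″, by the ortho-OH of ring A″, which closes the six-membered chromanone ring and leaves the cross-conjugated dienone of 10. The closest known reactions are anodic and hypervalent-iodine dearomatising para-spirocyclisations of 4-alkylphenols by tethered alcohols or carboxylic acids, and grisan-type oxidative phenol coupling; capture by a phenolic oxygen at a fully substituted carbon next to a tertiary carbinol, on a free polyphenol, is not known. C3″ holds the aroyl group on one face of the dihydrofuran ring, so its ortho oxygen can reach C8 only from that face and the spiro centre follows C3″ (cis ring fusion; 3″S in 9 is called 3″R in 10 only because the CIP ranking changes). Preparative C18 HPLC on an achiral phase removes the 8R,2″R,3″S diastereomer that comes from the 3″ epimer of 7.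

**Compound list**
1 | kaempferol, 3,5,7-trihydroxy-2-(4-hydroxyphenyl)chromen-4-one | O=c1c(O)c(-c2ccc(O)cc2)oc2cc(O)cc(O)c12 | starting material
2 | 2,5,7-trihydroxy-2-(4-hydroxyphenyl)chromane-3,4-dione (racemic; in flask) | O=C1C(=O)C(O)(c2ccc(O)cc2)Oc2cc(O)cc(O)c12 | intermediate
3 | open triketone 1-(4-hydroxyphenyl)-3-(2,4,6-trihydroxyphenyl)propane-1,2,3-trione (achiral; in flask) | O=C(c1ccc(O)cc1)C(=O)C(=O)c1c(O)cc(O)cc1O | intermediate
4 | 2,4,6-trihydroxy-2-(4-hydroxybenzoyl)benzofuran-3(2H)-one (racemic hemiketal of 3) | O=C(c1ccc(O)cc1)C1(O)Oc2cc(O)cc(O)c2C1=O | intermediate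
5 | (−)-epiafzelechin, (2R,3R)-2-(4-hydroxyphenyl)chromane-3,5,7-triol | Oc1cc(O)c2C[C@@H](O)[C@@H](c3ccc(O)cc3)Oc2c1 | starting material
6 | keto carbinol (2S)-2-hydroxy-1-(4-hydroxyphenyl)-2-[(2R,3R)-3,5,7-trihydroxy-2-(4-hydroxyphenyl)chroman-8-yl]-3-(2,4,6-trihydroxyphenyl)propane-1,3-dione (= 3″S; open form of its 7-O-hemiketal; in flask) | O=C(c1ccc(O)cc1)[C@](c1c(O)cc(O)c2C[C@@H](O)[C@@H](c3ccc(O)cc3)Oc12)(O)C(=O)c1c(O)cc(O)cc1O | intermediate
7 | triol carbinol (2S)-2,3-dihydroxy-3-(4-hydroxyphenyl)-2-[(2R,3R)-3,5,7-trihydroxy-2-(4-hydroxyphenyl)chroman-8-yl]-1-(2,4,6-trihydroxyphenyl)propan-1-one (= 3″S; C2″ unassigned, both epimers) | OC(c1ccc(O)cc1)[C@](c1c(O)cc(O)c2C[C@@H](O)[C@@H](c3ccc(O)cc3)Oc12)(O)C(=O)c1c(O)cc(O)cc1O | intermediate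
8 | open-chain quinone methide (2R)-2-hydroxy-3-(4-oxocyclohexa-2,5-dien-1-ylidene)-2-[(2R,3R)-3,5,7-trihydroxy-2-(4-hydroxyphenyl)chroman-8-yl]-1-(2,4,6-trihydroxyphenyl)propan-1-one (in flask; same C3″ geometry as 7, the descriptor follows the changed CIP ranking) | O=C1C=CC(=C[C@@](O)(c2c(O)cc(O)c3C[C@@H](O)[C@@H](c4ccc(O)cc4)Oc23)C(=O)c2c(O)cc(O)cc2O)C=C1 | intermediate
9 | dihydrofuran carbinol (in flask): (2R,3R)-epiafzelechin with O7 bonded to C2″ and C8 bonded to C3″; C2″ (S) carries H and 4-hydroxyphenyl, C3″ (S) carries OH and 2,4,6-trihydroxybenzoyl; aryl cis to 3″-OH | O=C(c1c(O)cc(O)cc1O)[C@@]1(O)[C@H](c2ccc(O)cc2)Oc2cc(O)c3C[C@@H](O)[C@@H](c4ccc(O)cc4)Oc3c21 | intermediate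
10 | CNP0170480.3: as 9, with O1″ of ring A″ bonded to flavan C8 (spiro atom of a 3″,5″,7″-trihydroxychroman-4″-one, cis-fused to the dihydrofuran ring) and flavan ring A as the 5-oxo cross-conjugated dienone (C6=C7, C4a=C8a); 2R,3R,8S,2″S,3″R | O=C1C=C2O[C@@H](c3ccc(O)cc3)[C@]3(O)C(=O)c4c(O)cc(O)cc4O[C@]23C2=C1C[C@@H](O)[C@@H](c1ccc(O)cc1)O2 | target

**Totals**
Total steps: 3. Longest linear sequence: 3 (1 → 4 → 7 → 10; 5 enters in step 2).

**Steps most likely to fail**

Step 3 (the proposed new step). The risks are over-oxidation of the two 4-hydroxyphenyl groups or of the product dienone, 6-exo closure of quinone methide 8 by an ortho-OH of ring A″ (giving a 3-hydroxyflavanone) instead of 5-exo closure by the 7-OH, and acid ionisation of the tertiary C3″ carbinol. The fallback uses known chemistry, sets out from 7 and comes back at 10. The cyclodehydration is run alone (p-TsOH·H2O, HFIP, 25 °C) and dihydrofuran carbinol 9 is isolated and purified. PhI(OAc)2 (1.05 equiv) in HFIP–MeCN at −20 °C then carries out the para-dearomatisation with internal O-capture as a reagent-bound process and gives 10. No compound outside the list is made (F0).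

Step 2. The risks are C6 instead of C8 attack, reversal of the hydroxyalkylation, and borohydride attacking the wrong ketone or base-induced retro-Claisen cleavage of the 2-hydroxy-1,3-diketone. The fallback sets out from 6 and comes back at 9. The coupling is stopped before the borohydride and 6 is isolated in its ring-closed form, the 7-O-hemiketal lactol F2. Ionic hydrogenation of this lactol (Et3SiH, TFA, CH2Cl2–MeCN, −20 °C) goes through the aryl- and O7-stabilised oxocarbenium ion. Equilibration of C2″ with p-TsOH·H2O in HFIP at 25 °C, by reversible ring opening to 8, then gives dihydrofuran carbinol 9, which is electrolysed as in the second stage of step 3.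

Step 1. The risks are further oxidation and hydrolytic cleavage of 4 to aryl glyoxylic and benzoic acids during bulk electrolysis. The fallback sets out from 1 and comes back at 4. PhI(OAc)2 in MeOH at 0 °C (the known oxidative 2,3-dimethoxylation of 3-hydroxyflavones) gives the 3-hydroxy-2,3-dimethoxyflavanone F1, which is isolated. 1 M HCl in THF–H2O at 40 °C hydrolyses it to 2, which ring-contracts through 3 to 4.

**Further compounds**
F1 | step 1 | 3,5,7-trihydroxy-2-(4-hydroxyphenyl)-2,3-dimethoxychroman-4-one (racemic) | COC1(c2ccc(O)cc2)Oc2cc(O)cc(O)c2C(=O)C1(O)OC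
F2 | step 2 | 7-O-hemiketal (lactol) of 6: as 9, but C2″ carries OH in place of H (both anomers); C3″ geometry as in 6 and 9 | O=C(c1c(O)cc(O)cc1O)[C@@]1(O)C(O)(c2ccc(O)cc2)Oc2cc(O)c3C[C@@H](O)[C@@H](c4ccc(O)cc4)Oc3c21
F0 | step 3 | none | none
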